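The data are simulated on assumed constants; the scatter is artificial.

I began at the late end of the earlier runs, where the eta run had nearly stopped moving: links stood at 22% and rings at 24% at 2.50 h. Here is what stood on the bench and what was asked.

| flask | first end groups | second end groups | remark | time |
|---|---|---|---|---|
| eta | 0.10 M | 0.10 M | run made earlier |  |
| delta | 0.10 M | 0.050 M | run made earlier |  |
| theta | 0.10 M | 0.075 M | run made earlier |  |
| beta | 0.050 M | 0.10 M | run made earlier |  |
| autumn | 0.10 M | 0.100 M | a closed flask charged with all of it at once and left for 4.0 h | 4.0 h |
| winter | 0.10 M | 0.100 M | one stirred flow tank at steady state, fed with the mixture as stated, mean residence time 4.0 h |  |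
| summer | 0.10 M (fed, over 2.00 h) | 0.100 M | a stirred flask in which first end groups is dosed at a steady rate over 2.00 h without added volume, worked up at 4.0 h | 4.0 h |
| midnight | 0.10 M | 0.100 M (fed, over 2.00 h) | all but second end groups at the start; second end groups goes in evenly over 2.00 h, the run ends at 4.0 h | 4.0 h |

| run | time / h | links / % | rings / % |
|---|---|---|---|
| eta | 0.200 | 9 | 6 |
| eta | 0.333 | 12 | 10 |
| eta | 0.417 | 16 | 11 |
| eta | 0.667 | 15 | 14 |
| eta | 1.00 | 22 | 18 |
| eta | 1.50 | 19 | 23 |
| eta | 2.50 | 22 | 24 |
| delta | 0.250 | 4 | 6 |
| delta | 0.417 | 7 | 12 |
| delta | 0.667 | 8 | 19 |
| delta | 0.833 | 8 | 19 |
| delta | 1.33 | 8 | 23 |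
| delta | 2.00 | 12 | 25 |
| delta | 3.00 | 9 | 31 |
| theta | 0.250 | 7 | 9 |
| theta | 0.417 | 9 | 12 |
| theta | 0.667 | 14 | 15 |
| theta | 0.833 | 14 | 18 |
| theta | 1.33 | 13 | 24 |
| theta | 2.00 | 18 | 24 |
| theta | 3.00 | 16 | 28 |
| beta | 0.250 | 14 | 12 |
| beta | 0.833 | 23 | 21 |
| beta | 1.33 | 25 | 23 |
| beta | 2.50 | 32 | 31 |
| beta | 3.00 | 32 | 32 |

(readings scatter by 1.5 percentage points)

- percent here means first end groups units held: one homo dimer counts as two
- the stated concentrations are those of everything mixed, before any reaction; amounts are the same in each set-up
- the analysis behind the earlier runs scatters by 1.5 percentage points, standard deviation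
- reactions considered so far: 2 first end groups -> homo dimer; first end groups + second end groups -> rings; first end groups + second end groups -> links; second end groups <-> dormant form
- the feed brings no volume worth counting
- the earlier runs were made in a closed, stirred flask

- order of the set-ups by the share of links in all that became links or rings, at the outlet or at the end, highest first (autumn / winter / summer / midnight)
- share of links in all that became links or rings, at the outlet or at the end, autumn
- share of links in all that became links or rings, at the outlet or at the end, winter
- share of links in all that became links or rings, at the outlet or at the end, summer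
- share of links in all that became links or rings, at the outlet or at the end, midnight

I divided the rate of links by the rate of rings, so that time dropped out. The beta run, with half of the first end groups, gave 10.0 M⁻¹ per molar of second end groups charged. So I let first end groups cancel and kept the eta value as the link slope, the link-to-ring ratio per molar of second end groups, a selectivity factor 9.17 M⁻¹. The delta run read 5.81 M⁻¹, so the slope is rough.

links / rings = link slope × level of second end groups

share of links = link slope × level / (1 + link slope × level)

Then I ordered the times. The runs held no reading of the dormant form, and I set no time for it. Of the times I could read, the shortest was a ring half-mark: in the eta run, rings reached half of their last reading at 0.417 h. Next came the dosing, 2.00 h, longer than that half-mark, and longest the run, 4.0 h. Autumn, charged as eta, should therefore end on eta's plateau, a share of 47.8%. Taking the same mark for midnight, the feed had brought 0.0209 M of second end groups by then, so I reckoned a share of 16.0%.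

The forecast ran autumn > summer > winter > midnight, with 47%, 41%, 45% and 33% for autumn, winter, summer and midnight, on the ground that “This single slope reproduces all four end points”. For midnight my share lay lower than the forecast's.

The flasks gave autumn > summer > winter > midnight: autumn 46.9%, winter 34.7%, summer 42.3%, midnight 20.6%.

    2 first end groups → homo dimer (k = 10.0 M⁻¹ h⁻¹)
    first end groups + second end groups → rings, rate k2*[first end groups] as long as [second end groups] is above zero (k = 0.450 h⁻¹)
    first end groups + second end groups → links (k = 8.30 M⁻¹ h⁻¹)
    second end groups ⇌ dormant form (K = 0.700, k = 2.70 h⁻¹)

Midnight's end ratio of links to rings, 0.260, divided by the link slope, reads as a level of 0.0283 M. The neighbouring flask was midnight with 0.025 M of first end groups. In place of a half-mark I took a rough half-time of first end groups from the starting rates of the homo dimer and ring steps at that charge, which gave 0.730 h. By then the feed had brought 0.0365 M, and the link slope gave a share of 25.1%. That flask gave 30.6%, with links at 21.3% and rings at 48.4%.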